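## Structural features

The target is an open-chain bis-bibenzyl made of four benzene rings. Ring A (3-methoxyphenyl) is linked by a CH2CH2 bridge to ring B, a 1,2,4-trisubstituted phenol. Ring B carries, ortho to its hydroxyl, a diaryl ether oxygen leading to the para-disubstituted ring C, and ring C is linked by a second CH2CH2 bridge to ring D (3-hydroxyphenyl). There is no stereocentre and no stereogenic double bond, so no neighbouring stereocentres have to be related; the problems are connectivity and the differentiation of oxygen functions. Three oxygens are phenolic in origin but must end up different: a methyl ether on ring A and free hydroxyls on rings B and D, so any protecting group has to come off without touching an aryl methyl ether. The free catechol-type monoether of ring B is oxidation-prone and both bridges have benzylic C–H bonds; otherwise the molecule is robust. The real difficulty is the diaryl ether: its oxygen sits on a hindered, ortho-oxygenated carbon of ring B and on a ring C that bears only an alkyl group para to it, so ring C offers no activation for a direct aryl–oxygen substitution. Ring C carries only the ether oxygen at C1 and the bridge at C4, with four unsubstituted CH positions. That 1,4-pattern is what a 2-oxygenated buta-1,3-diene and an acceptor-substituted terminal alkyne produce, so the key step grows ring C on the ring B oxygen by forming C2–C3 and C4–C5. The acceptor carbonyl then lies on the benzylic carbon of the C–D bridge, where it can be reduced away.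

## Logic of the disconnections

18 ⇒ 15. No skeletal bond is cut. The bridge CH2 next to ring C is traced back to a carbonyl and the two free phenols to benzyl ethers. This is done because a single reductive operation can undo all three changes, and because the carbonyl is exactly the handle a dienophile leaves behind. The gain is that 15 has no free phenol. The forward step must take C=O to CH2 and cleave two O–benzyl bonds while sparing the O–methyl bond, the diaryl ether and the arenes; it should pass through 16 and 17.

15 ⇒ 14. Ring C is taken back by two hydrogens to a cyclohexa-1,4-diene; no C–C bond is cut. This exposes the cycloadduct. The forward oxidation must remove hydride from the doubly allylic CH2 of 14 faster than it touches benzyl ethers or bridge C–H bonds, and before any acid can hydrolyse the aryl enol ether.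

14 ⇒ 8 + 13. C2–C3 and C4–C5 of ring C are cut in a retro-[4+2] sense. This divides the molecule into an A–B half that already carries the ether oxygen and a ring D unit of similar size, and it removes any need for an aryl–oxygen coupling. The forward step must be para-selective and both partners must survive heating without polymerising.

8 ⇒ 7 ⇒ 5 + 6. The exocyclic CH2 on the oxygen-bearing diene carbon is removed to reveal an ester carbonyl, and the O–acyl bond is then cut. The bond from the ring B oxygen to an sp2 carbon thereby becomes an ordinary phenol acylation with commercial 6. The forward carbonyl methylenation must accept an aryl ester that also contains a vinyl group, and 8 must be handled free of acid.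

5 ⇒ 4 ⇒ 1 + 2. The A–B bridge is taken back to an alkene and cut at the C=C bond, by way of 3. Both pieces are commercial, and 1 already has the two ring B oxygens differentiated: free at the position that becomes the ether, benzylated at the position that ends as the phenol. The olefination must run on a free phenol, and the saturation must not cleave the benzyl ether.

13 ⇒ 11 ⇒ 9. The bond between the carbonyl carbon and the alkyne carbon is cut, by way of 12, and then the amide C–N bond, by way of 10. An acyl substitution that stops at the ketone stage gives the terminal ynone from commercial 9 in two steps. The forward step must avoid over-addition and must keep the liberated amine from adding to the ynone.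

## Other disconnections considered

Alternative 1: The cut is in the A–B bridge, at both the bond from C1 of ring B to the benzylic CH and the bond from CH2 to C1 of ring A. In the forward sense the aryl bromide A1 would undergo bromine–lithium exchange with t-BuLi and add to the vinylboronic ester A2. Pd(OAc)2 with a chiral ferrocenyl bisphosphine would then couple the resulting boronate complex with the aryl triflate A3. The arylpalladium species adds to the vinyl terminus while the ring B aryl shifts from boron to the adjacent carbon, giving the benzylic boronate A4.

- In favour: three components and two C–C bonds are joined in one catalytic, low-temperature step, and benzyl and methyl ethers are compatible.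
- Against: the boron-bearing stereocentre is created only to be erased, so a protodeboronation is added before debenzylation. Lithium bromide from the exchange would be expected to slow the cationic arylpalladium pathway unless sequestered. A1 already contains rings B, C and D and the diaryl ether, so the hard bond of the target has to be made earlier by other means.
- Comparison, structure: it addresses the easiest part of the molecule, which steps 1 and 2 make from two commercial compounds, and leaves the diaryl ether unsolved. The chosen plan solves the ether by building ring C on the oxygen.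
- Comparison, mechanism: a metal-catalysed 1,2-metalate shift stands against a thermal pericyclic reaction. On mildness and catalytic character the alternative is the better, and on tolerance of the ether groups it is equal.
- Comparison, step economy: two steps follow the key step in both plans, but the route to A1 is longer than the four steps to 8, so the alternative is longer overall.

Alternative 2: The cut is at C1–C6 and C2–C3 of ring B, with C1 the bridge-bearing carbon. The aldehyde A5 would be converted into its pyrrolidine enamine A6, which adds in Michael fashion to the aryloxymethyl vinyl ketone A7. The resulting keto aldehyde closes by aldol condensation through the aryloxy-bearing carbon to give the cyclohexenone A8. Dehydrogenation to the phenol and debenzylation of ring D would follow.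

- In favour: the ether oxygen is attached to an sp3 carbon by simple O-alkylation, the same idea as acylating 5 in the chosen plan, and on that point the two are equal. Only one six-membered aldol closure is possible, so the 1,2,4-pattern of ring B is fixed by connectivity; that is better than relying on orbital-controlled para over meta selectivity. The ring B hydroxyl arises from the ketone and needs no protecting group, also a point in its favour.
- Against: A7 is a polymerisable α-aryloxy enone. A8 lies two oxidation levels below the arene, so it needs a four-electron dehydrogenation in the presence of two bibenzyl bridges, whereas 14 needs only a two-electron oxidation that should run at room temperature. A5 and A7 both require multistep preparation, A7 from a pre-formed ring C–D bibenzyl phenol.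
- Comparison: the mechanism is stepwise and polar rather than concerted. Two steps follow the key step in both plans, and the overall count would be comparable or slightly higher. The chosen plan is preferred for its much easier aromatisation and for using commercial 1 with the ring B oxygens already differentiated.

Alternative 3: The cut is at C1–C2 and C4–C5 of ring D, with C1 the bridge-bearing carbon. TiCl4 would promote attack of the terminal carbon of the bis-silyl dienolate A9 on the acetal carbon of the β-keto acetal A10. Closure of the central carbon onto the ketone, with loss of methanol and water, would give the salicylate A11. Ester hydrolysis, decarboxylation and debenzylation would follow.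

- In favour: the reaction runs at low temperature, the regiochemistry is fixed by the higher reactivity of the acetal, and the ring D hydroxyl appears unprotected. On regiocontrol by connectivity it equals the chosen plan, and on protecting-group economy at ring D it is better.
- Against: it builds the simplest ring of the target, which is commercial as 9. The ester carbon is introduced only to be expelled, through saponification of a 2,6-disubstituted benzoate and a forcing decarboxylation of a salicylic acid. A strong Lewis acid is used next to a benzyl aryl ether. A10 must already contain rings A, B and C and the diaryl ether, so the hard bond is again left to other chemistry.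
- Comparison: the mechanism is a stepwise Lewis-acid-mediated aldol sequence rather than a cycloaddition. Three steps follow the key step against two, atom economy is poorer, and the precursor is longer, so the chosen plan is shorter and puts its ring construction where the difficulty is.

Key step: step 7

Assumption (remark on the chemistry): the target is achiral, so the alkene geometry of 4 and the configuration of the transient carbinol in 17 need no control. The connectivity of 8, 13 and 14 was re-derived atom by atom and needs no correction. Benzyl is kept on both phenols because one hydrogenolysis removes both groups together with the ketone oxygen; the changes to the precursors are operational only (radical inhibitor, acid-free handling of 8 and 14, inverse acidic quench for 13).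

## Route

Step 1
Reactants: 1 4-(benzyloxy)-3-hydroxybenzaldehyde; 2 (3-methoxybenzyl)triphenylphosphonium chloride
Product: 4 2-(benzyloxy)-5-[2-(3-methoxyphenyl)ethenyl]phenol (E/Z mixture), via phosphorus ylide 3 (not isolated)
Conditions: 2 (1.2 equiv), t-BuOK (2.5 equiv), THF, 0 °C; then 1, 0 °C → rt
Reagents that add atoms: none
Why: Wittig olefination of an aromatic aldehyde with a semi-stabilised benzylic ylide; the extra base holds the phenol as its phenoxide, which is meta to the formyl group and so leaves the carbonyl electrophilic, and the alkene geometry is irrelevant because step 2 removes it.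

Step 2
Reactants: 4 2-(benzyloxy)-5-[2-(3-methoxyphenyl)ethenyl]phenol (E/Z mixture)
Product: 5 2-(benzyloxy)-5-[2-(3-methoxyphenyl)ethyl]phenol
Conditions: TsNHNH2 (5 equiv), NaOAc (6 equiv), DME/H2O, reflux
Reagents that add atoms: none
Why: Diimide reduction; HN=NH formed in the flask from the sulfonyl hydrazide transfers two hydrogens to the C=C bond in a concerted syn fashion and should leave the benzyl ether intact, which a palladium-catalysed hydrogenation would not.

Step 3
Reactants: 5 2-(benzyloxy)-5-[2-(3-methoxyphenyl)ethyl]phenol; 6 acryloyl chloride
Product: 7 2-(benzyloxy)-5-[2-(3-methoxyphenyl)ethyl]phenyl prop-2-enoate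
Conditions: 6 (1.2 equiv), Et3N (1.5 equiv), BHT (trace), CH2Cl2, −20 → 0 °C
Reagents that add atoms: none
Why: O-acylation of a phenol with an acid chloride; the ortho-benzyloxy group hinders the hydroxyl only slightly, and low temperature with an inhibitor should suppress polymerisation and conjugate addition to the acrylate.

Step 4
Reactants: 7 2-(benzyloxy)-5-[2-(3-methoxyphenyl)ethyl]phenyl prop-2-enoate
Product: 8 2-{2-(benzyloxy)-5-[2-(3-methoxyphenyl)ethyl]phenoxy}buta-1,3-diene
Conditions: Cp2TiMe2 (2.5 equiv), toluene/THF, 65 °C, dark, Ar; hexane, filtration through basic Al2O3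
Reagents that add atoms: dimethyltitanocene Cp2TiMe2, C[Ti+2]C.c1cc[cH-]c1.c1cc[cH-]c1
Why: Petasis methylenation; thermally generated Cp2Ti=CH2 adds across the ester C=O and the oxatitanacycle collapses to the enol ether, a reaction type established for aryl esters and for α,β-unsaturated esters; the medium is neither acidic nor basic, and exchange at the vinyl group is degenerate.

Step 5
Reactants: 9 3-(benzyloxy)phenylacetic acid
Product: 11 2-[3-(benzyloxy)phenyl]-N-methoxy-N-methylacetamide, via acyl imidazole 10 (not isolated)
Conditions: CDI (1.1 equiv), CH2Cl2, rt; then MeNHOMe·HCl (1.3 equiv), rt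
Reagents that add atoms: N,O-dimethylhydroxylamine hydrochloride, CNOC.Cl
Why: Amide formation through an acyl imidazole; the imidazole released on activation neutralises the hydrochloride, so no further base is needed.

Step 6
Reactants: 11 2-[3-(benzyloxy)phenyl]-N-methoxy-N-methylacetamide
Product: 13 1-[3-(benzyloxy)phenyl]but-3-yn-2-one, via magnesium hemiaminal adduct 12 (not isolated)
Conditions: HC≡CMgBr (2.5 equiv), THF, 0 °C → rt; inverse quench into cold 1 M HCl/Et2O
Reagents that add atoms: ethynylmagnesium bromide, C#C[Mg]Br
Why: Weinreb ketone synthesis; the chelated adduct 12 should persist until the quench and so prevent a second addition, and pouring the mixture into cold acid protonates the liberated amine before it can add to the terminal ynone.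

Step 7
Reactants: 8 2-{2-(benzyloxy)-5-[2-(3-methoxyphenyl)ethyl]phenoxy}buta-1,3-diene; 13 1-[3-(benzyloxy)phenyl]but-3-yn-2-one
Product: 14 2-[3-(benzyloxy)phenyl]-1-(4-{2-(benzyloxy)-5-[2-(3-methoxyphenyl)ethyl]phenoxy}cyclohexa-1,4-dien-1-yl)ethan-1-one
Conditions: 13 (1.5 equiv), BHT (5 mol %), toluene, 95 °C, sealed tube, Ar; concentrated, used crude
Reagents that add atoms: none
Why: The step is a concerted but asynchronous normal-electron-demand [4+2] cycloaddition between the s-cis form of diene 8, whose HOMO is raised by the oxygen lone pair on C2, and the LUMO of ynone 13, suprafacial on both partners. The closest known reaction type is the Diels–Alder reaction of 2-alkoxy- and 2-silyloxybuta-1,3-dienes with acetylenic ketones, which gives 1-acyl-4-oxycyclohexa-1,4-dienes. Ring C is closed intermolecularly as a six-membered carbocycle by two σ-bonds: C2–C3 joins the diene CH2 next to the aryloxy carbon to the ynone β-carbon, and C4–C5 joins the vinyl terminus to the acyl-bearing α-carbon. No stereocentre is created, since every ring atom of 14 is sp2 or CH2. The selectivity needed is para over meta, and it is secured because the largest HOMO coefficient of the diene lies on the CH2 attached to the oxygenated carbon and the largest LUMO coefficient of the ynone lies on its β-carbon; in the asynchronous transition state this places developing positive charge on the oxygen-bearing carbon and negative charge next to the carbonyl. The unhindered terminal alkyne is the only good 2π partner, and the trisubstituted enone of 14 is a much poorer dienophile, so a second addition is not expected. The inhibitor and the exclusion of acid guard against polymerisation and against hydrolysis of the aryl enol ether, which would sever the link between rings B and C.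

Step 8
Reactants: 14 2-[3-(benzyloxy)phenyl]-1-(4-{2-(benzyloxy)-5-[2-(3-methoxyphenyl)ethyl]phenoxy}cyclohexa-1,4-dien-1-yl)ethan-1-one
Product: 15 2-[3-(benzyloxy)phenyl]-1-(4-{2-(benzyloxy)-5-[2-(3-methoxyphenyl)ethyl]phenoxy}phenyl)ethan-1-one
Conditions: DDQ (1.1 equiv), toluene, 0 °C → rt
Reagents that add atoms: none
Why: Oxidative aromatisation of a 1,4-cyclohexadiene; hydride abstraction from a doubly allylic CH2 followed by proton loss is driven by aromatisation and should be far faster than any attack of one equivalent of DDQ on benzyl aryl ethers or bridge C–H bonds.

Step 9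
Reactants: 15 2-[3-(benzyloxy)phenyl]-1-(4-{2-(benzyloxy)-5-[2-(3-methoxyphenyl)ethyl]phenoxy}phenyl)ethan-1-one
Product: 18 2-{4-[2-(3-hydroxyphenyl)ethyl]phenoxy}-4-[2-(3-methoxyphenyl)ethyl]phenol (CNP0225725.0), via diphenolic ketone 16 (not isolated), via racemic benzylic alcohol 17 (not isolated)
Conditions: H2 (4 atm), 10% Pd/C, AcOH/EtOAc, HClO4 (cat.), 40 °C
Reagents that add atoms: none
Why: Catalytic hydrogenolysis; the O-benzyl bonds should cleave first, and under acid promotion the aryl ketone is reduced through carbinol 17, whose benzylic C–O bond is activated by the para-aryloxy group, while the methyl ether, the diaryl ether and the rings are inert under these conditions.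

## Compound list

1 | 4-(benzyloxy)-3-hydroxybenzaldehyde | O=Cc1ccc(OCc2ccccc2)c(O)c1 | starting material
2 | (3-methoxybenzyl)triphenylphosphonium chloride | COc1cccc(C[P+](c2ccccc2)(c2ccccc2)c2ccccc2)c1.[Cl-] | starting material
3 | (3-methoxybenzylidene)triphenylphosphorane | COc1cccc(C=P(c2ccccc2)(c2ccccc2)c2ccccc2)c1 | intermediate (not isolated)
4 | 2-(benzyloxy)-5-[2-(3-methoxyphenyl)ethenyl]phenol (E/Z mixture, geometry not defined) | COc1cccc(C=Cc2ccc(OCc3ccccc3)c(O)c2)c1 | intermediate
5 | 2-(benzyloxy)-5-[2-(3-methoxyphenyl)ethyl]phenol | COc1cccc(CCc2ccc(OCc3ccccc3)c(O)c2)c1 | intermediate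
6 | acryloyl chloride | C=CC(=O)Cl | starting material
7 | 2-(benzyloxy)-5-[2-(3-methoxyphenyl)ethyl]phenyl prop-2-enoate | C=CC(=O)Oc1cc(CCc2cccc(OC)c2)ccc1OCc1ccccc1 | intermediate
8 | 2-{2-(benzyloxy)-5-[2-(3-methoxyphenyl)ethyl]phenoxy}buta-1,3-diene | C=CC(=C)Oc1cc(CCc2cccc(OC)c2)ccc1OCc1ccccc1 | intermediate
9 | 3-(benzyloxy)phenylacetic acid | O=C(O)Cc1cccc(OCc2ccccc2)c1 | starting material
10 | 2-[3-(benzyloxy)phenyl]-1-(1H-imidazol-1-yl)ethan-1-one | O=C(Cc1cccc(OCc2ccccc2)c1)n1ccnc1 | intermediate (not isolated)
11 | 2-[3-(benzyloxy)phenyl]-N-methoxy-N-methylacetamide | CON(C)C(=O)Cc1cccc(OCc2ccccc2)c1 | intermediate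
12 | bromomagnesium 1-[3-(benzyloxy)phenyl]-2-[methoxy(methyl)amino]but-3-yn-2-olate (racemic) | C#CC(O[Mg]Br)(Cc1cccc(OCc2ccccc2)c1)N(C)OC | intermediate (not isolated)
13 | 1-[3-(benzyloxy)phenyl]but-3-yn-2-one | C#CC(=O)Cc1cccc(OCc2ccccc2)c1 | intermediate
14 | 2-[3-(benzyloxy)phenyl]-1-(4-{2-(benzyloxy)-5-[2-(3-methoxyphenyl)ethyl]phenoxy}cyclohexa-1,4-dien-1-yl)ethan-1-one | O=C(Cc1cccc(OCc2ccccc2)c1)C1=CCC(Oc2cc(CCc3cccc(OC)c3)ccc2OCc2ccccc2)=CC1 | intermediate
15 | 2-[3-(benzyloxy)phenyl]-1-(4-{2-(benzyloxy)-5-[2-(3-methoxyphenyl)ethyl]phenoxy}phenyl)ethan-1-one | O=C(Cc1cccc(OCc2ccccc2)c1)c1ccc(Oc2cc(CCc3cccc(OC)c3)ccc2OCc2ccccc2)cc1 | intermediate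
16 | 1-(4-{2-hydroxy-5-[2-(3-methoxyphenyl)ethyl]phenoxy}phenyl)-2-(3-hydroxyphenyl)ethan-1-one | O=C(Cc1cccc(O)c1)c1ccc(Oc2cc(CCc3cccc(OC)c3)ccc2O)cc1 | intermediate (not isolated)
17 | 2-{4-[1-hydroxy-2-(3-hydroxyphenyl)ethyl]phenoxy}-4-[2-(3-methoxyphenyl)ethyl]phenol (racemic) | OC(Cc1cccc(O)c1)c1ccc(Oc2cc(CCc3cccc(OC)c3)ccc2O)cc1 | intermediate (not isolated)
18 | 2-{4-[2-(3-hydroxyphenyl)ethyl]phenoxy}-4-[2-(3-methoxyphenyl)ethyl]phenol | COc1cccc(CCc2ccc(O)c(Oc3ccc(CCc4cccc(O)c4)cc3)c2)c1 | target

## Step count and least certain steps

Total step count: 9. Longest linear sequence: 7 steps (steps 1–4 and 7–9); the ynone branch (steps 5 and 6) joins at step 7.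

Step 7 (key step). An aryloxy group is a weaker donor than an alkoxy or silyloxy group, so the cycloaddition may be slow relative to thermal oligomerisation of the terminal ynone, and some leakage to the meta regioisomer is possible. The fallback gives up the cycloaddition and makes the diaryl ether by nucleophilic aromatic substitution. It sets out from 5, which is heated with 4-fluorobenzaldehyde and K2CO3 in DMF at 120 °C to give 4-{2-(benzyloxy)-5-[2-(3-methoxyphenyl)ethyl]phenoxy}benzaldehyde F1. Commercial 3-(benzyloxy)benzyl bromide and PPh3 in refluxing toluene give [3-(benzyloxy)benzyl]triphenylphosphonium bromide F2. Wittig reaction of F1 with F2 (t-BuOK, THF) gives 1-(benzyloxy)-2-(4-{2-[3-(benzyloxy)phenyl]ethenyl}phenoxy)-4-[2-(3-methoxyphenyl)ethyl]benzene F3 as an E/Z mixture. Hydrogenation over 10% Pd/C in EtOAc/EtOH saturates the alkene and removes both benzyl groups, so the fallback comes back to the route at 18.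

Step 4. At the temperature needed to release Cp2Ti=CH2 from Cp2TiMe2, the acrylate or the product diene may polymerise, and the enol ether may hydrolyse during isolation. The fallback masks the vinyl group. It sets out from 5, which is acylated with 3-chloropropanoyl chloride and pyridine in CH2Cl2 at 0 °C to give 2-(benzyloxy)-5-[2-(3-methoxyphenyl)ethyl]phenyl 3-chloropropanoate F4. Methylenation of this non-polymerisable ester with Cp2TiMe2 gives 1-(benzyloxy)-2-[(4-chlorobut-1-en-2-yl)oxy]-4-[2-(3-methoxyphenyl)ethyl]benzene F5. Elimination of HCl with t-BuOK in THF at 0 °C then unveils the diene, and the fallback comes back to the route at 8.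

Step 6. The liberated N,O-dimethylhydroxylamine may add in conjugate fashion to the terminal ynone during the quench, and the basic acetylide may enolise the arylacetamide, leaving conversion incomplete. The fallback builds the ynone by oxidation instead of acyl substitution. It sets out from 11, which is reduced with i-Bu2AlH in THF at −78 °C to 2-[3-(benzyloxy)phenyl]acetaldehyde F6. Addition of HC≡CMgBr gives racemic 1-[3-(benzyloxy)phenyl]but-3-yn-2-ol F7, and oxidation with Dess–Martin periodinane in CH2Cl2 comes back to the route at 13.

Step 9. The carbonyl hydrogenolysis may stall at the carbinol stage, or turnover may slow once the free phenols occupy the catalyst surface. The fallback separates the two reductions. It sets out from 15, which is treated with Et3SiH and CF3CO2H in CH2Cl2 (0 °C → rt); this ionic hydrogenation of the electron-rich aryl ketone should give 1-(benzyloxy)-2-(4-{2-[3-(benzyloxy)phenyl]ethyl}phenoxy)-4-[2-(3-methoxyphenyl)ethyl]benzene F8. Neutral hydrogenolysis over 10% Pd/C in EtOAc/MeOH then removes the two benzyl groups and comes back to the route at 18.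

## Further compounds

F1 | step 7 | 4-{2-(benzyloxy)-5-[2-(3-methoxyphenyl)ethyl]phenoxy}benzaldehyde | COc1cccc(CCc2ccc(OCc3ccccc3)c(Oc3ccc(C=O)cc3)c2)c1
F2 | step 7 | [3-(benzyloxy)benzyl]triphenylphosphonium bromide | [Br-].c1ccc(COc2cccc(C[P+](c3ccccc3)(c3ccccc3)c3ccccc3)c2)cc1
F3 | step 7 | 1-(benzyloxy)-2-(4-{2-[3-(benzyloxy)phenyl]ethenyl}phenoxy)-4-[2-(3-methoxyphenyl)ethyl]benzene (E/Z mixture, geometry not defined) | COc1cccc(CCc2ccc(OCc3ccccc3)c(Oc3ccc(C=Cc4cccc(OCc5ccccc5)c4)cc3)c2)c1
F4 | step 4 | 2-(benzyloxy)-5-[2-(3-methoxyphenyl)ethyl]phenyl 3-chloropropanoate | ClCCC(=O)Oc1cc(CCc2cccc(OC)c2)ccc1OCc1ccccc1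
F5 | step 4 | 1-(benzyloxy)-2-[(4-chlorobut-1-en-2-yl)oxy]-4-[2-(3-methoxyphenyl)ethyl]benzene | C=C(CCCl)Oc1cc(CCc2cccc(OC)c2)ccc1OCc1ccccc1
F6 | step 6 | 2-[3-(benzyloxy)phenyl]acetaldehyde | O=CCc1cccc(OCc2ccccc2)c1
F7 | step 6 | 1-[3-(benzyloxy)phenyl]but-3-yn-2-ol (racemic) | C#CC(O)Cc1cccc(OCc2ccccc2)c1
F8 | step 9 | 1-(benzyloxy)-2-(4-{2-[3-(benzyloxy)phenyl]ethyl}phenoxy)-4-[2-(3-methoxyphenyl)ethyl]benzene | COc1cccc(CCc2ccc(OCc3ccccc3)c(Oc3ccc(CCc4cccc(OCc5ccccc5)c4)cc3)c2)c1
A1 | alternative 1 | 1-(benzyloxy)-2-(4-{2-[3-(benzyloxy)phenyl]ethyl}phenoxy)-4-bromobenzene | Brc1ccc(OCc2ccccc2)c(Oc2ccc(CCc3cccc(OCc4ccccc4)c3)cc2)c1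
A2 | alternative 1 | 2-ethenyl-4,4,5,5-tetramethyl-1,3,2-dioxaborolane (vinylboronic acid pinacol ester) | C=CB1OC(C)(C)C(C)(C)O1
A3 | alternative 1 | 3-methoxyphenyl trifluoromethanesulfonate | COc1cccc(OS(=O)(=O)C(F)(F)F)c1
A4 | alternative 1 | 2-{1-[4-(benzyloxy)-3-(4-{2-[3-(benzyloxy)phenyl]ethyl}phenoxy)phenyl]-2-(3-methoxyphenyl)ethyl}-4,4,5,5-tetramethyl-1,3,2-dioxaborolane (configuration at the boron-bearing carbon not defined; centre removed later) | COc1cccc(CC(B2OC(C)(C)C(C)(C)O2)c2ccc(OCc3ccccc3)c(Oc3ccc(CCc4cccc(OCc5ccccc5)c4)cc3)c2)c1
A5 | alternative 2 | 4-(3-methoxyphenyl)butanal | COc1cccc(CCCC=O)c1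
A6 | alternative 2 | 1-[(1E)-4-(3-methoxyphenyl)but-1-en-1-yl]pyrrolidine | COc1cccc(CC/C=C/N2CCCC2)c1
A7 | alternative 2 | 1-(4-{2-[3-(benzyloxy)phenyl]ethyl}phenoxy)but-3-en-2-one | C=CC(=O)COc1ccc(CCc2cccc(OCc3ccccc3)c2)cc1
A8 | alternative 2 | 2-(4-{2-[3-(benzyloxy)phenyl]ethyl}phenoxy)-4-[2-(3-methoxyphenyl)ethyl]cyclohex-2-en-1-one (racemic) | O=C1CCC(CCc2cccc(OC)c2)C=C1Oc1ccc(CCc2cccc(OCc3ccccc3)c2)cc1
A9 | alternative 3 | 1-methoxy-1,3-bis(trimethylsilyloxy)buta-1,3-diene | COC(O[Si](C)(C)C)=CC(=C)O[Si](C)(C)C
A10 | alternative 3 | 5-(4-{2-(benzyloxy)-5-[2-(3-methoxyphenyl)ethyl]phenoxy}phenyl)-1,1-dimethoxypentan-3-one | COC(OC)CC(=O)CCc1ccc(Oc2cc(CCc3cccc(OC)c3)ccc2OCc2ccccc2)cc1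
A11 | alternative 3 | methyl 2-[2-(4-{2-(benzyloxy)-5-[2-(3-methoxyphenyl)ethyl]phenoxy}phenyl)ethyl]-6-hydroxybenzoate | COC(=O)c1c(O)cccc1CCc1ccc(Oc2cc(CCc3cccc(OC)c3)ccc2OCc2ccccc2)cc1
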